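The runs were generated by integration with made-up constants; scatter was added.

A one-step world, where Rx and Ek give Ej and stop, is not this flask, for in the north-west run Ej falls from 70.8% at 15.0 min to 16.8% at 80.0 min while Ve climbs, so we count how long Ej has stood.

| flask | Rx | Ek | Ry | remark | time |
|---|---|---|---|---|---|
| west | 0.78 M | 1.2 equiv | 0.039 M | run made earlier |  |
| south-west | 0.78 M | 0.60 equiv | 0.039 M | run made earlier |  |
| south | 0.78 M | 0.90 equiv | 0.039 M | run made earlier |  |
| north-west | 1.6 M | 1.2 equiv | 0.039 M | run made earlier |  |
| epsilon | 0.78 M | 1.20 equiv | 0.0390 M | a closed flask charged with all of it at once and left for 80 min | 80 min |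
| beta | 0.78 M | 1.20 equiv (fed, over 40.0 min) | 0.0390 M | a stirred flask in which Ek is dosed at a steady rate over 40.0 min without added volume, worked up at 80 min | 80 min |
| alpha | 0.78 M (fed, over 40.0 min) | 1.20 equiv | 0.0390 M | a stirred flask in which Rx is dosed at a steady rate over 40.0 min without added volume, worked up at 80 min | 80 min |
| delta | 0.78 M | 1.20 equiv | 0.0390 M | one stirred flow tank at steady state, fed with the mixture as stated, mean residence time 80 min |  |

| run | time / min | Ej / % | Ve / % |
|---|---|---|---|
| west | 6.00 | 84.5 | 9.6 |
| west | 12.0 | 75.6 | 20.7 |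
| west | 25.0 | 56.1 | 38.6 |
| west | 40.0 | 41.3 | 54.3 |
| west | 80.0 | 16.0 | 78.0 |
| south-west | 15.0 | 41.2 | 15.1 |
| south-west | 30.0 | 27.7 | 25.6 |
| south-west | 50.0 | 18.2 | 36.6 |
| south-west | 60.0 | 14.8 | 39.5 |
| south-west | 80.0 | 9.8 | 44.7 |
| south | 15.0 | 62.0 | 22.4 |
| south | 30.0 | 45.2 | 39.2 |
| south | 50.0 | 28.8 | 55.1 |
| south | 60.0 | 24.0 | 61.3 |
| south | 80.0 | 15.4 | 70.6 |
| north-west | 15.0 | 70.8 | 26.7 |
| north-west | 30.0 | 52.3 | 46.7 |
| north-west | 50.0 | 33.5 | 64.0 |
| north-west | 60.0 | 27.8 | 70.2 |
| north-west | 80.0 | 16.8 | 80.4 |

(readings scatter by 0.5 percentage points)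

- the stated concentrations are those of everything mixed, before any reaction; amounts are the same in each set-up
- the feed brings no volume worth counting
- the earlier runs were made in a closed, stirred flask

1. the set-up with the highest amount of Ej at the outlet or at the end, in percent of the Rx put in ("none" if the first two lie within 2 percentage points) (epsilon / beta / alpha / delta / none)
2. amount of Ej at the outlet or at the end, in percent of the Rx put in, epsilon
3. amount of Ej at the outlet or at the end, in percent of the Rx put in, beta
4. amount of Ej at the outlet or at the end, in percent of the Rx put in, alpha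
5. amount of Ej at the outlet or at the end, in percent of the Rx put in, delta

In the west run Ej and Ve already sum to 94.1% at 6.00 min, close to the Rx charge less the Ry, 95.0%, and we take that as the pool of Ej. The north-west fall reads as a lifetime of Ej of 45.2 min, and the time held divided by that lifetime is the lifetime count, 1.77 here. With Ej falling first order from that pool, a closed flask keeps the pool times the exponential of minus the count, 16.2% for epsilon, while a steady tank keeps the pool over one plus the count, 34.3% for delta, which is more. Rx dosed over 40.0 min makes Ej on average at mid-dose, so we give alpha a count of 1.33 and 25.2%, less than delta and under the forecast's figure.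

The forecast reads the decay of Ej as first order, “the same in all runs”, and gives 16.5% for epsilon, 25% for beta, 26.2% for alpha and 34% for delta, choosing delta.

The flask gives 17.0%, 25.6%, 27.4% and 34.2% in that order, and the best is delta.

    Ej → Ve (k = 3.60 × 10⁻⁴ s⁻¹)
    Ej + Ry → EjRy (k = 0.00440 M⁻¹ s⁻¹)
    Rx + Ek → Ej + Yx (k = 0.0490 M⁻¹ s⁻¹)

In epsilon the step of Rx with Ek, half-life 0.25 min as charged, ran while Rx stood, and its half-life is far shorter than that of Ej to Ve, 32 min, the rate-limiting step on the way from Rx to Ve; Ej then went on to Ve, while EjRy ends at 5.00% of the Rx charged, which matches the charge of Ry counted against Rx, 5.00%. Counted back, epsilon's Ej is 1.72 lifetimes old and delta's 1.78, beside our 1.77. Delta leads alpha by 6.8 percentage points, and the choice turns to none with a lead under 2 points. Beta dosed over a tenth of the run counts 1.68 lifetimes from mid-dose and ends at 18.5%.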